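**Retrosynthetic overview**

1. 25 ⇒ enal 23 (oxirane C1–C2–O closed last, through a bromohydrin) ⇒ trienolide 21 (allylic oxidation of C15) ⇒ diol-yne 19 + CO (lactone closed through the C11–C12 bond by palladium cyclocarbonylation).
2. 19 ⇒ p-quinone monoketal 4 ⇒ phenol 1 + silylacetylene 2. Every ring substituent is set by conjugate addition or enolate chemistry around the C9 ketone (C5 by rhodium-catalysed asymmetric alkenylation, then C10, C7, C8, C9); C6 comes from the ketal.
3. Ring order: cyclohexane C5–C10 (the arene ring of 1, dearomatised in step 2), then the lactone ring O8–C12–C11–C7–C8 (step 15), then the oxirane (step 17).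
4. Feature that makes the key step possible: in the chair of ring C5–C10 the C8 hydroxyl and the C7 ethynyl group (C11≡C13) are trans and both equatorial, so C12 bound to O8 reaches C11 for a 5-exo-dig closure to the trans-fused lactone. The axial O9 (trans-1,3 to the alkyne) cannot reach it and O6 is already acylated.

Key step: step 15

Remark (numbering and descriptors): elemane-type locants are used for all intermediates. Ring carbons are C5–C10; C10 bears CH3 (C14) and C1–C2; C5 bears C4(=C3)–C15; C6 bears the isobutyrate; C7 bears C11(=C13); C8 bears the lactone oxygen (C12 is the lactone carbonyl); C9 bears the free hydroxyl. β is the ring face of the C5 side chain and the C10 methyl group, α the other face.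

**Route**

Step 1
Reactants: 1 3-bromo-4-methoxyphenol; 2 ethynyltriisopropylsilane
Product: 3 4-methoxy-3-[(triisopropylsilyl)ethynyl]phenol
Conditions: Pd(PPh3)2Cl2 (3 mol %), CuI (6 mol %), i-Pr2NH, DMF, 80 °C
Reagents that add atoms: none
Why: Sonogashira coupling of the aryl bromide with the terminal alkyne tolerates the free phenol and installs C11/C13 with a bulky silyl cap that later shields the alkyne terminus.

Step 2
Reactants: 3 4-methoxy-3-[(triisopropylsilyl)ethynyl]phenol
Product: 4 4,4-dimethoxy-3-[(triisopropylsilyl)ethynyl]cyclohexa-2,5-dien-1-one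
Conditions: PhI(OAc)2, MeOH, 0 °C
Reagents that add atoms: methanol, CO
Why: oxidative dearomatisation of a 4-methoxyphenol with a hypervalent iodine reagent in methanol gives the p-quinone monoketal, which stores the future C6 carbonyl as a ketal and creates no stereocentre.

Step 3
Reactants: 4 4,4-dimethoxy-3-[(triisopropylsilyl)ethynyl]cyclohexa-2,5-dien-1-one; 5 potassium isopropenyltrifluoroborate
Product: 6 (5R)-4,4-dimethoxy-5-(prop-1-en-2-yl)-3-[(triisopropylsilyl)ethynyl]cyclohex-2-en-1-one (5β-isopropenyl enone)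
Conditions: [Rh(cod)2]BF4 (3 mol %), (R)-BINAP (3.3 mol %), Et3N (0.2 equiv), toluene/H2O (10:1), 30 °C
Reagents that add atoms: none
Why: rhodium-catalysed asymmetric conjugate addition (Hayashi–Miyaura reaction) of the alkenylborate goes to the only β-unsubstituted enone carbon (C5), and the chiral bisphosphine selects the enone face and sets C5, (R)-BINAP being the antipode expected to give 5R by analogy with cyclohex-2-enone.

Step 4
Reactants: 6 (5R)-4,4-dimethoxy-5-(prop-1-en-2-yl)-3-[(triisopropylsilyl)ethynyl]cyclohex-2-en-1-one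
Product: 7 (5R,6S)-4,4-dimethoxy-6-methyl-5-(prop-1-en-2-yl)-3-[(triisopropylsilyl)ethynyl]cyclohex-2-en-1-one (10-methyl trans to the 5-isopropenyl group)
Conditions: LiN(i-Pr)2, THF, −78 °C; MeI, −78 → −20 °C
Reagents that add atoms: iodomethane, CI
Why: kinetic enolate alkylation at C10, the only enolisable position, brings in the methyl group trans to the C5 isopropenyl group, and this C10 configuration is erased again in step 5.

Step 5
Reactants: 7 (5R,6S)-4,4-dimethoxy-6-methyl-5-(prop-1-en-2-yl)-3-[(triisopropylsilyl)ethynyl]cyclohex-2-en-1-one; 8 phenyl vinyl sulfoxide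
Product: 9 6,6-dimethoxy-10β-methyl-10α-[2-(phenylsulfinyl)ethyl]-5β-isopropenyl-7-[(triisopropylsilyl)ethynyl]cyclohex-7-en-9-one (sulfoxide epimers)
Conditions: LiN(i-Pr)2, THF, −78 °C; 8, −78 → 0 °C; aq. NH4Cl
Reagents that add atoms: none
Why: Michael addition of the tetrasubstituted enolate to phenyl vinyl sulfoxide (a vinyl cation equivalent) takes place at C10 anti to the adjacent pseudoaxial C5 isopropenyl group, which fixes the quaternary centre with CH3 cis to isopropenyl.

Step 6
Reactants: 9 6,6-dimethoxy-10β-methyl-10α-[2-(phenylsulfinyl)ethyl]-5β-isopropenyl-7-[(triisopropylsilyl)ethynyl]cyclohex-7-en-9-one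
Product: 10 6,6-dimethoxy-10β-methyl-5β-isopropenyl-7-[(triisopropylsilyl)ethynyl]-10α-vinylcyclohex-7-en-9-one
Conditions: NaHCO3, xylenes, 135 °C
Reagents that add atoms: none
Why: sulfoxide pyrolysis (thermal syn-elimination) can only give the terminal C1=C2 alkene because C10 is quaternary, and no stereocentre is touched.

Step 7
Reactants: 10 6,6-dimethoxy-10β-methyl-5β-isopropenyl-7-[(triisopropylsilyl)ethynyl]-10α-vinylcyclohex-7-en-9-one
Product: 11 6,6-dimethoxy-10β-methyl-5β-isopropenyl-7β-[(triisopropylsilyl)ethynyl]-10α-vinylcyclohexan-9-one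
Conditions: [(Ph3P)CuH]6 (0.4 equiv), H2O, THF, 25 °C
Reagents that add atoms: none
Why: copper hydride conjugate reduction by hydrocupration of the C7=C8 bond delivers hydride to C7 on the face anti to the C5 isopropenyl group, so the alkynyl group ends β (cis to isopropenyl), while the bulky silyl group guards the alkyne terminus against 1,6-attack and the neopentyl C9 carbonyl is not reduced.

Step 8
Reactants: 11 6,6-dimethoxy-10β-methyl-5β-isopropenyl-7β-[(triisopropylsilyl)ethynyl]-10α-vinylcyclohexan-9-one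
Product: 13 8α-(tert-butyldimethylsilyloxy)-6,6-dimethoxy-10β-methyl-5β-isopropenyl-7β-[(triisopropylsilyl)ethynyl]-10α-vinylcyclohexan-9-one, via silyl enol ether 12 (not isolated)
Conditions: KN(SiMe3)2, t-BuMe2SiCl, THF, −78 → 0 °C; then mCPBA, NaHCO3, CH2Cl2, −20 °C
Reagents that add atoms: tert-butyldimethylsilyl chloride, CC(C)(C)[Si](C)(C)Cl; 3-chloroperbenzoic acid, OOC(=O)c1cccc(Cl)c1
Why: Rubottom oxidation, in which enolisation is possible only toward C8, the peracid attacks the electron-rich enol ether anti to the C7 alkynyl group and the pseudoaxial C10 methyl group, and silyl migration gives the 8α-silyloxy ketone trans to the alkyne.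

Step 9
Reactants: 13 8α-(tert-butyldimethylsilyloxy)-6,6-dimethoxy-10β-methyl-5β-isopropenyl-7β-[(triisopropylsilyl)ethynyl]-10α-vinylcyclohexan-9-one
Product: 14 8α-(tert-butyldimethylsilyloxy)-6,6-dimethoxy-10β-methyl-5β-isopropenyl-7β-[(triisopropylsilyl)ethynyl]-10α-vinylcyclohexan-9α-ol
Conditions: LiBH(s-Bu)3, THF, −78 °C; aq. NH4Cl
Reagents that add atoms: none
Why: ketone reduction with a bulky trialkylborohydride should proceed by equatorial (β-face) attack, as in the reduction of 4,4-dimethyl-3-oxo triterpenoids and 2-alkoxycyclohexanones, and give the axial 9α-alcohol cis to O8.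

Step 10
Reactants: 14 8α-(tert-butyldimethylsilyloxy)-6,6-dimethoxy-10β-methyl-5β-isopropenyl-7β-[(triisopropylsilyl)ethynyl]-10α-vinylcyclohexan-9α-ol
Product: 15 8α,9α-bis(tert-butyldimethylsilyloxy)-6,6-dimethoxy-10β-methyl-5β-isopropenyl-7β-[(triisopropylsilyl)ethynyl]-10α-vinylcyclohexane
Conditions: t-BuMe2SiOTf, 2,6-lutidine, CH2Cl2, −78 → 0 °C
Reagents that add atoms: tert-butyldimethylsilyl trifluoromethanesulfonate, CC(C)(C)[Si](C)(C)OS(=O)(=O)C(F)(F)F
Why: silylation of the hindered axial alcohol with a silyl triflate masks O9 so that O6 can later be acylated alone, and the hindered dimethyl ketal should survive the lutidine-buffered conditions.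

Step 11
Reactants: 15 8α,9α-bis(tert-butyldimethylsilyloxy)-6,6-dimethoxy-10β-methyl-5β-isopropenyl-7β-[(triisopropylsilyl)ethynyl]-10α-vinylcyclohexane
Product: 16 8α,9α-bis(tert-butyldimethylsilyloxy)-10β-methyl-5β-isopropenyl-7β-[(triisopropylsilyl)ethynyl]-10α-vinylcyclohexan-6-one
Conditions: PPTS (0.2 equiv), acetone/H2O (10:1), 45 °C
Reagents that add atoms: water, O
Why: acid-catalysed ketal hydrolysis under mild conditions leaves the two secondary silyl ethers and the β,γ-unsaturated ketone untouched, and C5 and C7 keep their equatorial, thermodynamically preferred substituents.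

Step 12
Reactants: 16 8α,9α-bis(tert-butyldimethylsilyloxy)-10β-methyl-5β-isopropenyl-7β-[(triisopropylsilyl)ethynyl]-10α-vinylcyclohexan-6-one
Product: 17 8α,9α-bis(tert-butyldimethylsilyloxy)-10β-methyl-5β-isopropenyl-7β-[(triisopropylsilyl)ethynyl]-10α-vinylcyclohexan-6β-ol
Conditions: LiBH(s-Bu)3, THF, −78 °C; aq. NH4Cl
Reagents that add atoms: none
Why: selectride reduction, in which the axial (β) approach to C6 is blocked by the syn-axial C10 methyl group, so hydride enters from the α-face and gives the axial 6β-alcohol cis to both neighbours, as in the reduction of isopulegone to neoisopulegol.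

Step 13
Reactants: 17 8α,9α-bis(tert-butyldimethylsilyloxy)-10β-methyl-5β-isopropenyl-7β-[(triisopropylsilyl)ethynyl]-10α-vinylcyclohexan-6β-ol
Product: 18 8α,9α-bis(tert-butyldimethylsilyloxy)-10β-methyl-5β-isopropenyl-7β-[(triisopropylsilyl)ethynyl]-10α-vinylcyclohex-6β-yl isobutyrate
Conditions: (i-PrCO)2O, DMAP, Et3N, CH2Cl2, 40 °C
Reagents that add atoms: isobutyric anhydride, CC(C)C(=O)OC(=O)C(C)C
Why: DMAP-catalysed acylation (nucleophilic acyl-transfer catalysis) of the only free hydroxyl group installs the ester without affecting any stereocentre.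

Step 14
Reactants: 18 8α,9α-bis(tert-butyldimethylsilyloxy)-10β-methyl-5β-isopropenyl-7β-[(triisopropylsilyl)ethynyl]-10α-vinylcyclohex-6β-yl isobutyrate
Product: 19 7β-ethynyl-8α,9α-dihydroxy-10β-methyl-5β-isopropenyl-10α-vinylcyclohex-6β-yl isobutyrate
Conditions: Bu4NF, AcOH, THF, 25 → 45 °C
Reagents that add atoms: none
Why: fluoride-mediated desilylation cleaves both O–Si bonds and the C(sp)–Si bond in one operation, with the acetic acid buffer protecting the isobutyrate, which cannot migrate to the trans-1,3-related O8.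

Step 15
Reactants: 19 7β-ethynyl-8α,9α-dihydroxy-10β-methyl-5β-isopropenyl-10α-vinylcyclohex-6β-yl isobutyrate
Product: 21 9α-hydroxy-6β-(isobutyryloxy)elema-1,3,11(13)-trien-12,8α-olide, via alkoxycarbonylpalladium iodide 20 (not isolated)
Conditions: PdI2 (5 mol %), PBu3 (10 mol %), CO (7 bar), MeCN, 75 °C
Reagents that add atoms: carbon monoxide, [C-]#[O+]
Why: Mechanism: PdI2/PBu3 and CO convert the equatorial O8–H reversibly into the alkoxycarbonylpalladium species 20, whose Pd–C12 bond adds syn across C11≡C13 so that C12 bonds to C11 and closes the lactone, after which HI cleaves the C13–Pd bond to leave the exocyclic methylene and return divalent palladium. The closest known reaction type is the palladium-catalysed cyclocarbonylation of trans-2-ethynylcyclohexanols to trans-fused α-methylene-γ-butyrolactones. The one ring that closes (C12–O8–C8–C7–C11) does so in a 5-exo-dig mode. No stereocentre is created; the trans ring fusion is inherited from C7 and C8, set in steps 7 and 8. The step needs O8 to win over O9 and the alkyne to win over the two alkenes: the axial O9 is trans-1,3 to the ethynyl group and cannot bridge to it, O6 is already acylated, and alkenes insert into the Pd–CO2R bond far more slowly than an alkyne held next to it.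

Step 16
Reactants: 21 9α-hydroxy-6β-(isobutyryloxy)elema-1,3,11(13)-trien-12,8α-olide
Product: 23 9α-hydroxy-6β-(isobutyryloxy)-15-oxoelema-1,3,11(13)-trien-12,8α-olide, via allylic alcohol 22 (not isolated)
Conditions: SeO2 (0.3 equiv), t-BuOOH, CH2Cl2, 25 °C; then MnO2, CH2Cl2, 25 °C
Reagents that add atoms: tert-butyl hydroperoxide, CC(C)(C)OO
Why: selenium dioxide allylic oxidation (ene reaction then [2,3]-shift) followed by MnO2 oxidation of the allylic alcohol should act only on the isopropenyl group, the one electron-rich alkene with allylic hydrogens, at its methyl group (C15) because allylic strain holds C5–H in the nodal plane of the π bond, and MnO2 leaves the non-allylic C9 hydroxyl alone.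

Step 17
Reactants: 23 9α-hydroxy-6β-(isobutyryloxy)-15-oxoelema-1,3,11(13)-trien-12,8α-olide
Product: 25 (1R)-1,2-epoxy-9α-hydroxy-6β-(isobutyryloxy)-15-oxoelema-3,11(13)-dien-12,8α-olide (the target), via bromohydrin 24 (not isolated)
Conditions: NBS, H2O/DME (1:4), 0 °C; then Ag2O, CH2Cl2, 25 °C
Reagents that add atoms: water, O
Why: bromohydrin formation and ring closure, in which Br+ adds to the more open face of the only electron-rich double bond (C1=C2, CH2 turned toward C9, open face toward the axial C9–OH), water opens the bromonium ion from the opposite side, and silver-assisted loss of bromide therefore leaves the oxirane oxygen on the hindered face between C14 and C5, which is the (1R) configuration, both regioisomeric bromohydrins converging on the same epoxide.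

**Compound list**

1 | 3-bromo-4-methoxyphenol | COc1ccc(O)cc1Br | starting material
2 | ethynyltriisopropylsilane | C#C[Si](C(C)C)(C(C)C)C(C)C | starting material
3 | 4-methoxy-3-[(triisopropylsilyl)ethynyl]phenol | COc1ccc(O)cc1C#C[Si](C(C)C)(C(C)C)C(C)C | intermediate
4 | 4,4-dimethoxy-3-[(triisopropylsilyl)ethynyl]cyclohexa-2,5-dien-1-one | O=C1C=C(C#C[Si](C(C)C)(C(C)C)C(C)C)C(OC)(OC)C=C1 | intermediate
5 | potassium isopropenyltrifluoroborate | CC(=C)[B-](F)(F)F.[K+] | starting material
6 | (5R)-4,4-dimethoxy-5-(prop-1-en-2-yl)-3-[(triisopropylsilyl)ethynyl]cyclohex-2-en-1-one | O=C1C=C(C#C[Si](C(C)C)(C(C)C)C(C)C)C(OC)(OC)[C@@H](C(C)=C)C1 | intermediate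
7 | (5R,6S)-4,4-dimethoxy-6-methyl-5-(prop-1-en-2-yl)-3-[(triisopropylsilyl)ethynyl]cyclohex-2-en-1-one | C=C(C)[C@H]1[C@H](C)C(=O)C=C(C#C[Si](C(C)C)(C(C)C)C(C)C)C1(OC)OC | intermediate
8 | phenyl vinyl sulfoxide | C=CS(=O)c1ccccc1 | starting material
9 | 6,6-dimethoxy-10β-methyl-10α-[2-(phenylsulfinyl)ethyl]-5β-isopropenyl-7-[(triisopropylsilyl)ethynyl]cyclohex-7-en-9-one (sulfoxide epimers) | O=C1C=C(C#C[Si](C(C)C)(C(C)C)C(C)C)C(OC)(OC)[C@@H](C(C)=C)[C@]1(C)CCS(=O)c1ccccc1 | intermediate
10 | 6,6-dimethoxy-10β-methyl-5β-isopropenyl-7-[(triisopropylsilyl)ethynyl]-10α-vinylcyclohex-7-en-9-one | O=C1C=C(C#C[Si](C(C)C)(C(C)C)C(C)C)C(OC)(OC)[C@@H](C(C)=C)[C@]1(C)C=C | intermediate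
11 | 6,6-dimethoxy-10β-methyl-5β-isopropenyl-7β-[(triisopropylsilyl)ethynyl]-10α-vinylcyclohexan-9-one | O=C1C[C@@H](C#C[Si](C(C)C)(C(C)C)C(C)C)C(OC)(OC)[C@@H](C(C)=C)[C@]1(C)C=C | intermediate
12 | 9-(tert-butyldimethylsilyloxy)-8-ene silyl enol ether of 11 | CC(C)(C)[Si](C)(C)OC1=C[C@@H](C#C[Si](C(C)C)(C(C)C)C(C)C)C(OC)(OC)[C@@H](C(C)=C)[C@]1(C)C=C | intermediate (not isolated)
13 | 8α-(tert-butyldimethylsilyloxy)-6,6-dimethoxy-10β-methyl-5β-isopropenyl-7β-[(triisopropylsilyl)ethynyl]-10α-vinylcyclohexan-9-one | O=C1[C@H](O[Si](C)(C)C(C)(C)C)[C@@H](C#C[Si](C(C)C)(C(C)C)C(C)C)C(OC)(OC)[C@@H](C(C)=C)[C@]1(C)C=C | intermediate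
14 | 8α-(tert-butyldimethylsilyloxy)-6,6-dimethoxy-10β-methyl-5β-isopropenyl-7β-[(triisopropylsilyl)ethynyl]-10α-vinylcyclohexan-9α-ol | CC(C)(C)[Si](C)(C)O[C@@H]1[C@@H](C#C[Si](C(C)C)(C(C)C)C(C)C)C(OC)(OC)[C@@H](C(C)=C)[C@](C)(C=C)[C@@H]1O | intermediate
15 | 8α,9α-bis(tert-butyldimethylsilyloxy)-6,6-dimethoxy-10β-methyl-5β-isopropenyl-7β-[(triisopropylsilyl)ethynyl]-10α-vinylcyclohexane | CC(C)(C)[Si](C)(C)O[C@@H]1[C@@H](C#C[Si](C(C)C)(C(C)C)C(C)C)C(OC)(OC)[C@@H](C(C)=C)[C@](C)(C=C)[C@@H]1O[Si](C)(C)C(C)(C)C | intermediate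
16 | 8α,9α-bis(tert-butyldimethylsilyloxy)-10β-methyl-5β-isopropenyl-7β-[(triisopropylsilyl)ethynyl]-10α-vinylcyclohexan-6-one | CC(C)(C)[Si](C)(C)O[C@@H]1[C@@H](C#C[Si](C(C)C)(C(C)C)C(C)C)C(=O)[C@@H](C(C)=C)[C@](C)(C=C)[C@@H]1O[Si](C)(C)C(C)(C)C | intermediate
17 | 8α,9α-bis(tert-butyldimethylsilyloxy)-10β-methyl-5β-isopropenyl-7β-[(triisopropylsilyl)ethynyl]-10α-vinylcyclohexan-6β-ol | CC(C)(C)[Si](C)(C)O[C@@H]1[C@@H](C#C[Si](C(C)C)(C(C)C)C(C)C)[C@@H](O)[C@@H](C(C)=C)[C@](C)(C=C)[C@@H]1O[Si](C)(C)C(C)(C)C | intermediate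
18 | 8α,9α-bis(tert-butyldimethylsilyloxy)-10β-methyl-5β-isopropenyl-7β-[(triisopropylsilyl)ethynyl]-10α-vinylcyclohex-6β-yl isobutyrate | CC(C)(C)[Si](C)(C)O[C@@H]1[C@@H](C#C[Si](C(C)C)(C(C)C)C(C)C)[C@@H](OC(=O)C(C)C)[C@@H](C(C)=C)[C@](C)(C=C)[C@@H]1O[Si](C)(C)C(C)(C)C | intermediate
19 | 7β-ethynyl-8α,9α-dihydroxy-10β-methyl-5β-isopropenyl-10α-vinylcyclohex-6β-yl isobutyrate | O[C@@H]1[C@@H](C#C)[C@@H](OC(=O)C(C)C)[C@@H](C(C)=C)[C@](C)(C=C)[C@@H]1O | intermediate
20 | iodo-bis(tributylphosphine)palladium alkoxycarbonyl complex on O8 of 19 (divalent palladium) | O=C(O[C@@H]1[C@@H](C#C)[C@@H](OC(=O)C(C)C)[C@@H](C(C)=C)[C@](C)(C=C)[C@@H]1O)[Pd-2](I)([P+](CCCC)(CCCC)CCCC)[P+](CCCC)(CCCC)CCCC | intermediate (not isolated)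
21 | 9α-hydroxy-6β-(isobutyryloxy)elema-1,3,11(13)-trien-12,8α-olide | C=C1C(=O)O[C@@H]2[C@@H]1[C@@H](OC(=O)C(C)C)[C@@H](C(C)=C)[C@](C)(C=C)[C@@H]2O | intermediate
22 | 9α,15-dihydroxy-6β-(isobutyryloxy)elema-1,3,11(13)-trien-12,8α-olide | C=C1C(=O)O[C@@H]2[C@@H]1[C@@H](OC(=O)C(C)C)[C@@H](C(=C)CO)[C@](C)(C=C)[C@@H]2O | intermediate (not isolated)
23 | 9α-hydroxy-6β-(isobutyryloxy)-15-oxoelema-1,3,11(13)-trien-12,8α-olide | C=C1C(=O)O[C@@H]2[C@@H]1[C@@H](OC(=O)C(C)C)[C@@H](C(=C)C=O)[C@](C)(C=C)[C@@H]2O | intermediate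
24 | (1R)-2-bromo-1,9α-dihydroxy-6β-(isobutyryloxy)-15-oxoelema-3,11(13)-dien-12,8α-olide | C=C1C(=O)O[C@@H]2[C@@H]1[C@@H](OC(=O)C(C)C)[C@@H](C(=C)C=O)[C@](C)([C@@H](O)CBr)[C@@H]2O | intermediate (not isolated)
25 | (1R)-1,2-epoxy-9α-hydroxy-6β-(isobutyryloxy)-15-oxoelema-3,11(13)-dien-12,8α-olide (CNP0496100.1) | C=C1C(=O)O[C@@H]2[C@@H]1[C@@H](OC(=O)C(C)C)[C@@H](C(=C)C=O)[C@](C)([C@@H]1CO1)[C@@H]2O | target

**Step count and risks**

Total step count: 17. Longest linear sequence: 17 steps (1 → 25).

Steps most likely to fail: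

Step 15. The alkoxycarbonylpalladium species may be diverted before it reaches the alkyne (closure onto the neighbouring C9 hydroxyl, insertion of the C10 vinyl group), or electrophilic palladium may act on the 1,5-diene, so that conversion to the lactone stalls. Fallback (radical closure of the same C11–C12 bond): starting from 19, selective acylation of the equatorial O8–H with Se-phenyl carbonochloridoselenoate (pyridine, CH2Cl2, −40 °C) gives the Se-phenyl selenocarbonate F1. Capping the axial O9–H in the same flask (Et3SiOTf, 2,6-lutidine, −78 °C), so that it cannot displace phenylselenolate, gives the O9-triethylsilyl selenocarbonate F2. Slow addition of Bu3SnH with AIBN in benzene at 80 °C generates the O8-alkoxycarbonyl radical, which closes 5-exo-dig onto C11 and, after hydrogen transfer to C13, gives the O9-silylated lactone F3. HF·pyridine in THF then returns to 21.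

Step 16. The ene step may lose site selectivity (attack at C5–H or at the lactone C7–H) or over-oxidise. Fallback (halogenation, then oxidation): starting from 21, allylic chlorination with double-bond shift (N-chlorosuccinimide, PhSeCl (10 mol %), CH2Cl2, 25 °C), which needs an electron-rich alkene with allylic hydrogens and so touches only the isopropenyl group, gives the 15-chloro trienolide F4. Kornblum-type oxidation with trimethylamine N-oxide in DMSO at 25 °C converts F4 into enal 23.

Step 17. Bromonium formation may not discriminate the two faces of C1=C2 well enough, or ring closure of the regioisomeric bromohydrin may be slow, so that the epoxide forms as a C1-epimer mixture or in low yield. Fallback (reagent-controlled resolution in place of substrate control): starting from 23, a non-directed epoxidation (MeReO3 (cat.), 3-cyanopyridine, 30 % H2O2, CH2Cl2) should give 25 together with its (1S)-epoxide epimer F5. Hydrolytic kinetic resolution with water and the (R,R)-configured [Co(salen)]OAc complex (trivalent cobalt; salen = dianion of N,N′-bis(3,5-di-tert-butylsalicylidene)-1,2-cyclohexanediamine), the antipode that by the usual sense consumes (S)-alkyloxiranes, hydrolyses F5 to the (1S)-1,2-diol F6 and leaves 25, which is separated by chromatography. Because direct epoxidation is expected to favour F5, this fallback secures configuration at the cost of material.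

Further compounds
F1 | step 15 | Se-phenyl O8-selenocarbonate of 19 (O9–H free) | O=C([Se]c1ccccc1)O[C@@H]1[C@@H](C#C)[C@@H](OC(=O)C(C)C)[C@@H](C(C)=C)[C@](C)(C=C)[C@@H]1O
F2 | step 15 | Se-phenyl O8-selenocarbonate of 19 with O9 triethylsilyl ether | O=C([Se]c1ccccc1)O[C@@H]1[C@@H](C#C)[C@@H](OC(=O)C(C)C)[C@@H](C(C)=C)[C@](C)(C=C)[C@@H]1O[Si](CC)(CC)CC
F3 | step 15 | 6β-(isobutyryloxy)-9α-(triethylsilyloxy)elema-1,3,11(13)-trien-12,8α-olide | C=C1C(=O)O[C@@H]2[C@@H]1[C@@H](OC(=O)C(C)C)[C@@H](C(C)=C)[C@](C)(C=C)[C@@H]2O[Si](CC)(CC)CC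
F4 | step 16 | 15-chloro-9α-hydroxy-6β-(isobutyryloxy)elema-1,3,11(13)-trien-12,8α-olide | C=C1C(=O)O[C@@H]2[C@@H]1[C@@H](OC(=O)C(C)C)[C@@H](C(=C)CCl)[C@](C)(C=C)[C@@H]2O
F5 | step 17 | (1S)-1,2-epoxy-9α-hydroxy-6β-(isobutyryloxy)-15-oxoelema-3,11(13)-dien-12,8α-olide (C1 epimer of 25) | C=C1C(=O)O[C@@H]2[C@@H]1[C@@H](OC(=O)C(C)C)[C@@H](C(=C)C=O)[C@](C)([C@H]1CO1)[C@@H]2O
F6 | step 17 | (1S)-1,2,9α-trihydroxy-6β-(isobutyryloxy)-15-oxoelema-3,11(13)-dien-12,8α-olide | C=C1C(=O)O[C@@H]2[C@@H]1[C@@H](OC(=O)C(C)C)[C@@H](C(=C)C=O)[C@](C)([C@H](O)CO)[C@@H]2O
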